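**Retrosynthetic overview**
1. Target 26 ⇐ O9-silyl ether 25 ⇐ seco-diene 24 by ring-closing metathesis of C4=C5; the ten-membered carbocycle is closed last.
2. 24 ⇐ alcohol 22 by Mitsunobu esterification with isobutyric acid, which inverts C8.
3. 22 ⇐ aldehyde 10 + bromobutenolide 20 by an intermolecular zinc Barbier carbonyl allylation; this forms C7–C8 and the α-methylene-γ-lactone and is the fragment union.
4. 10 ⇐ 2-C-methyl-D-ribono-1,4-lactone 1 (C9 and C10 from the chiral pool; furanone by acetylide addition and gold cycloisomerisation). 20 ⇐ (S)-5-(hydroxymethyl)butyrolactone 11 (C6 from the chiral pool).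
5. Ring order: 3(2H)-furanone, then butenolide/α-methylene lactone, then the ten-membered carbocycle.

Assumption: germacrane numbering is used (C1 ketone, C2=C3 furanone alkene, C4=C5, C6 lactone carbinol, C8 ester carbinol, C9 free carbinol, C10 quaternary, C11=C13 methylene, C12 lactone carbonyl); 1, 4, 11 and 23 are taken as commercial.

**Step 1**
Reactants: 1 2-C-methyl-D-ribono-1,4-lactone
Product: 2 3,5-bis-O-(tert-butyldimethylsilyl)-2-C-methyl-D-ribono-1,4-lactone
Conditions: TBSCl (2.4 equiv), imidazole, DMAP (cat.), DMF, 40 °C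
Reagents that add atoms: tert-butyldimethylsilyl chloride, CC(C)(C)[Si](C)(C)Cl
Why: Silyl ether formation takes the primary and the secondary hydroxyl and leaves the hindered tertiary C2–OH free, with no stereocentre touched.

**Step 2**
Reactants: 2 3,5-bis-O-(tert-butyldimethylsilyl)-2-C-methyl-D-ribono-1,4-lactone
Product: 3 3,5-bis-O-(tert-butyldimethylsilyl)-2-C-methyl-2-O-(trimethylsilyl)-D-ribono-1,4-lactone
Conditions: TMSOTf, 2,6-lutidine, CH2Cl2, −78 → 0 °C
Reagents that add atoms: trimethylsilyl trifluoromethanesulfonate, C[Si](C)(C)OS(=O)(=O)C(F)(F)F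
Why: Silylation of the tertiary alcohol with a silyl triflate masks the acidic OH, so one equivalent of acetylide suffices and no alkoxide is present to trigger silyl migration.

**Step 3**
Reactants: 3 3,5-bis-O-(tert-butyldimethylsilyl)-2-C-methyl-2-O-(trimethylsilyl)-D-ribono-1,4-lactone; 4 2-methylbut-1-en-3-yne
Product: 7 3,5-bis-O-(tert-butyldimethylsilyl)-2-C-methyl-1-C-(3-methylbut-3-en-1-yn-1-yl)-D-ribofuranose, via lithium 3-methylbut-3-en-1-yn-1-ide 5 (not isolated), via O-trimethylsilyl hemiketal 6 (not isolated)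
Conditions: 4 (1.6 equiv), n-BuLi (1.5 equiv), THF, −78 °C; then 3, −78 °C; then 0.5 M aq HCl, THF, 0 °C
Reagents that add atoms: none
Why: A lithium acetylide adds once to the lactone carbonyl (the tetrahedral lithium hemiketal alkoxide survives at −78 °C) and dilute acid then cleaves the labile tertiary TMS ether; the three ring stereocentres are unchanged and the new anomeric centre is inconsequential.

**Step 4**
Reactants: 7 3,5-bis-O-(tert-butyldimethylsilyl)-2-C-methyl-1-C-(3-methylbut-3-en-1-yn-1-yl)-D-ribofuranose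
Product: 8 (2R)-2-[(1R,2R)-1,3-bis(tert-butyldimethylsilyloxy)-2-hydroxypropyl]-2-methyl-5-(prop-1-en-2-yl)furan-3(2H)-one
Conditions: (Ph3P)AuNTf2 (5 mol %), toluene, rt
Reagents that add atoms: none
Why: Gold-catalysed 5-endo-dig hydroalkoxylation (cycloisomerisation of the α-hydroxy ynone in equilibrium with its hemiketal) adds the tertiary C10–OH to the activated alkyne and hemiketal collapse gives the 3(2H)-furanone; no bond to the quaternary C10 centre is broken.

**Step 5**
Reactants: 8 (2R)-2-[(1R,2R)-1,3-bis(tert-butyldimethylsilyloxy)-2-hydroxypropyl]-2-methyl-5-(prop-1-en-2-yl)furan-3(2H)-one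
Product: 9 (2R)-2-[(1R,2R)-1-(tert-butyldimethylsilyloxy)-2,3-dihydroxypropyl]-2-methyl-5-(prop-1-en-2-yl)furan-3(2H)-one
Conditions: CSA (0.2 equiv), MeOH/CH2Cl2 (1:1), 0 °C
Reagents that add atoms: none
Why: Acid-catalysed methanolysis (selective desilylation) removes the primary TBS ether far faster than the secondary one next to the quaternary carbon.

**Step 6**
Reactants: 9 (2R)-2-[(1R,2R)-1-(tert-butyldimethylsilyloxy)-2,3-dihydroxypropyl]-2-methyl-5-(prop-1-en-2-yl)furan-3(2H)-one
Product: 10 (2S)-2-(tert-butyldimethylsilyloxy)-2-[(2R)-2-methyl-3-oxo-5-(prop-1-en-2-yl)-2,3-dihydrofuran-2-yl]acetaldehyde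
Conditions: NaIO4, THF/pH 7 buffer, 0 °C; used at once
Reagents that add atoms: none
Why: Periodate glycol cleavage excises the terminal carbon and unveils the C8 aldehyde under neutral conditions, so the α-silyloxy centre C9 is not epimerised.

**Step 7**
Reactants: 11 (S)-5-(hydroxymethyl)dihydrofuran-2(3H)-one
Product: 12 (S)-5-oxotetrahydrofuran-2-carbaldehyde
Conditions: Dess–Martin periodinane, CH2Cl2, 0 °C → rt; used crude
Reagents that add atoms: none
Why: Dess–Martin oxidation without base preserves the α-acyloxy stereocentre (future C6).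

**Step 8**
Reactants: 12 (S)-5-oxotetrahydrofuran-2-carbaldehyde
Product: 13 (S)-5-vinyldihydrofuran-2(3H)-one
Conditions: Ph3PCH3Br (1.3 equiv), KN(SiMe3)2 (1.25 equiv), THF, 0 °C; then 12, −78 → 0 °C
Reagents that add atoms: methyltriphenylphosphonium bromide, C[P+](c1ccccc1)(c1ccccc1)c1ccccc1.[Br-]
Why: Wittig methylenation; the non-stabilised ylide adds to the aldehyde at −78 °C much faster than it enolises it or attacks the lactone, so C6 keeps its configuration.

**Step 9**
Reactants: 13 (S)-5-vinyldihydrofuran-2(3H)-one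
Product: 15 (5S)-3-(phenylselanyl)-5-vinyldihydrofuran-2(3H)-one, via lithium enolate 14 (not isolated)
Conditions: LiN(iPr)2 (1.05 equiv), THF, −78 °C; then PhSeBr, −78 °C
Reagents that add atoms: benzeneselenenyl bromide, Br[Se]c1ccccc1
Why: α-Selenenylation of the lactone lithium enolate; the new C–Se centre forms as a mixture that does not matter because it is destroyed in step 11.

**Step 10**
Reactants: 15 (5S)-3-(phenylselanyl)-5-vinyldihydrofuran-2(3H)-one
Product: 17 (5S)-3-(hydroxymethyl)-3-(phenylselanyl)-5-vinyldihydrofuran-2(3H)-one, via lithium selanyl enolate 16 (not isolated)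
Conditions: LiN(iPr)2 (1.1 equiv), THF, −78 °C; then HCHO (gas, from cracked paraformaldehyde), −78 → −40 °C; sat. aq NH4Cl
Reagents that add atoms: formaldehyde, C=O
Why: Aldol addition of the selenium-stabilised enolate to monomeric formaldehyde installs the future C13 carbon; the quaternary centre is again an inconsequential mixture.

**Step 11**
Reactants: 17 (5S)-3-(hydroxymethyl)-3-(phenylselanyl)-5-vinyldihydrofuran-2(3H)-one
Product: 19 (5R)-3-(hydroxymethyl)-5-vinylfuran-2(5H)-one, via selenoxide 18 (not isolated)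
Conditions: 30% H2O2 (2.5 equiv), CH2Cl2, 0 °C → rt, no amine base
Reagents that add atoms: none
Why: Selenoxide syn-elimination takes the ring C–H (elimination toward the carbinol would give an enol and is disfavoured) to give the butenolide; base is left out because the doubly allylic C6–H of the product is acidic.

**Step 12**
Reactants: 19 (5R)-3-(hydroxymethyl)-5-vinylfuran-2(5H)-one
Product: 20 (5R)-3-(bromomethyl)-5-vinylfuran-2(5H)-one
Conditions: CBr4, PPh3, CH2Cl2, 0 °C
Reagents that add atoms: carbon tetrabromide, BrC(Br)(Br)Br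
Why: Appel bromination of the primary allylic alcohol under neutral conditions leaves C6 untouched.

**Step 13 (key fragment union)**
Reactants: 20 (5R)-3-(bromomethyl)-5-vinylfuran-2(5H)-one; 10 (2S)-2-(tert-butyldimethylsilyloxy)-2-[(2R)-2-methyl-3-oxo-5-(prop-1-en-2-yl)-2,3-dihydrofuran-2-yl]acetaldehyde
Product: 22 (4R,5R)-4-{(1R,2R)-2-(tert-butyldimethylsilyloxy)-1-hydroxy-2-[(2R)-2-methyl-3-oxo-5-(prop-1-en-2-yl)-2,3-dihydrofuran-2-yl]ethyl}-3-methylidene-5-vinyldihydrofuran-2(3H)-one, via allylzinc bromide 21 (not isolated)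
Conditions: 10 (1.0 equiv), 20 (1.5 equiv), Zn dust (3 equiv), THF/sat. aq NH4Cl (2:1), 0 °C → rt
Reagents that add atoms: none
Why: Zinc Barbier carbonyl allylation: allylzinc 21 attacks the aldehyde through its ring carbon C7 in a closed six-membered chair (allyl transposition unveils the exo-methylene), bonding anti to the C6 vinyl group (6,7-trans) and, because the ring fixes the allyl geometry and the aldehyde residue sits equatorial, giving the 7,8-anti carbinol (8R, the C8 epimer of the target), which is also the face the polar Felkin–Anh model predicts for the α-silyloxy aldehyde.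

**Step 14**
Reactants: 22 (the 8R alcohol); 23 isobutyric acid
Product: 24 (1S,2R)-2-(tert-butyldimethylsilyloxy)-2-[(2R)-2-methyl-3-oxo-5-(prop-1-en-2-yl)-2,3-dihydrofuran-2-yl]-1-[(2R,3S)-4-methylidene-5-oxo-2-vinyltetrahydrofuran-3-yl]ethyl 2-methylpropanoate
Conditions: PPh3, DIAD (premixed, 0 °C), then 23 (3 equiv) and 22, toluene, 0 °C → rt
Reagents that add atoms: none
Why: Mitsunobu esterification: SN2 displacement of the activated C8 oxygen by isobutyrate inverts C8 from R to S and installs the ester in one operation.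

**Step 15**
Reactants: 24 (seco-diene isobutyrate)
Product: 25 (4Z,6R,7S,8S,9R,10R)-9-(tert-butyldimethylsilyloxy)-8-(2-methylpropanoyloxy)-1-oxo-3,10-epoxygermacra-2,4,11(13)-trien-12,6-olide
Conditions: second-generation Hoveyda–Grubbs catalyst (15 mol %, in portions), 1,4-benzoquinone (10 mol %), toluene (1 mM), 90 °C
Reagents that add atoms: none
Why: Ring-closing metathesis of the C6 vinyl group with the furanone isopropenyl group, driven by loss of ethylene at high dilution; the electron-poor 1,1-disubstituted methylene lactone does not compete, the bridged nine-membered oxacycle can only hold the Z alkene, and no stereocentre is touched.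

**Step 16**
Reactants: 25 (O9-TBS macrocycle)
Product: 26 CNP0265772.1, (4Z,6R,7S,8S,9R,10R)-9-hydroxy-8-(2-methylpropanoyloxy)-1-oxo-3,10-epoxygermacra-2,4,11(13)-trien-12,6-olide
Conditions: HF·pyridine, pyridine, THF, 0 °C → rt
Reagents that add atoms: none
Why: Fluoride-mediated desilylation under buffered, weakly acidic conditions frees the C9 hydroxyl without acyl migration from O8 and without harming the methylene lactone or the furanone.

**Compound list**
1 | 2-C-methyl-D-ribono-1,4-lactone, (3R,4R,5R)-3,4-dihydroxy-5-(hydroxymethyl)-3-methyloxolan-2-one | O=C1[C@](C)(O)[C@H](O)[C@@H](CO)O1 | starting material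
2 | 3,5-bis-O-(tert-butyldimethylsilyl)-2-C-methyl-D-ribono-1,4-lactone | O=C1[C@](C)(O)[C@H](O[Si](C)(C)C(C)(C)C)[C@@H](CO[Si](C)(C)C(C)(C)C)O1 | intermediate
3 | 3,5-bis-O-(tert-butyldimethylsilyl)-2-C-methyl-2-O-(trimethylsilyl)-D-ribono-1,4-lactone | O=C1[C@](C)(O[Si](C)(C)C)[C@H](O[Si](C)(C)C(C)(C)C)[C@@H](CO[Si](C)(C)C(C)(C)C)O1 | intermediate
4 | 2-methylbut-1-en-3-yne | C=C(C)C#C | starting material
5 | lithium 3-methylbut-3-en-1-yn-1-ide (in flask) | [Li]C#CC(C)=C | intermediate
6 | O-trimethylsilyl hemiketal, 2-O-TMS ether of 7 (in flask; both anomers) | C=C(C)C#CC1(O)[C@](C)(O[Si](C)(C)C)[C@H](O[Si](C)(C)C(C)(C)C)[C@@H](CO[Si](C)(C)C(C)(C)C)O1 | intermediate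
7 | 3,5-bis-O-(tert-butyldimethylsilyl)-2-C-methyl-1-C-(3-methylbut-3-en-1-yn-1-yl)-D-ribofuranose (hemiketal; both anomers) | C=C(C)C#CC1(O)[C@](C)(O)[C@H](O[Si](C)(C)C(C)(C)C)[C@@H](CO[Si](C)(C)C(C)(C)C)O1 | intermediate
8 | (2R)-2-[(1R,2R)-1,3-bis(tert-butyldimethylsilyloxy)-2-hydroxypropyl]-2-methyl-5-(prop-1-en-2-yl)furan-3(2H)-one | C=C(C)C1=CC(=O)[C@](C)(O1)[C@H](O[Si](C)(C)C(C)(C)C)[C@H](O)CO[Si](C)(C)C(C)(C)C | intermediate
9 | (2R)-2-[(1R,2R)-1-(tert-butyldimethylsilyloxy)-2,3-dihydroxypropyl]-2-methyl-5-(prop-1-en-2-yl)furan-3(2H)-one | C=C(C)C1=CC(=O)[C@](C)(O1)[C@H](O[Si](C)(C)C(C)(C)C)[C@H](O)CO | intermediate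
10 | (2S)-2-(tert-butyldimethylsilyloxy)-2-[(2R)-2-methyl-3-oxo-5-(prop-1-en-2-yl)-2,3-dihydrofuran-2-yl]acetaldehyde | C=C(C)C1=CC(=O)[C@](C)(O1)[C@H](O[Si](C)(C)C(C)(C)C)C=O | intermediate
11 | (S)-5-(hydroxymethyl)dihydrofuran-2(3H)-one | OC[C@H]1OC(=O)CC1 | starting material
12 | (S)-5-oxotetrahydrofuran-2-carbaldehyde | O=C[C@H]1OC(=O)CC1 | intermediate
13 | (S)-5-vinyldihydrofuran-2(3H)-one | C=C[C@H]1OC(=O)CC1 | intermediate
14 | lithium enolate of 13 (in flask) | C=C[C@H]1OC(O[Li])=CC1 | intermediate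
15 | (5S)-3-(phenylselanyl)-5-vinyldihydrofuran-2(3H)-one (C3 epimers) | C=C[C@H]1OC(=O)C([Se]c2ccccc2)C1 | intermediate
16 | lithium enolate of 15 (in flask) | C=C[C@H]1OC(O[Li])=C([Se]c2ccccc2)C1 | intermediate
17 | (5S)-3-(hydroxymethyl)-3-(phenylselanyl)-5-vinyldihydrofuran-2(3H)-one (C3 epimers) | C=C[C@H]1OC(=O)C(CO)([Se]c2ccccc2)C1 | intermediate
18 | selenoxide of 17 (in flask) | C=C[C@H]1OC(=O)C(CO)([Se](=O)c2ccccc2)C1 | intermediate
19 | (5R)-3-(hydroxymethyl)-5-vinylfuran-2(5H)-one | C=C[C@H]1OC(=O)C(CO)=C1 | intermediate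
20 | (5R)-3-(bromomethyl)-5-vinylfuran-2(5H)-one | C=C[C@H]1OC(=O)C(CBr)=C1 | intermediate
21 | allylzinc bromide from 20 (in flask) | C=C[C@H]1OC(=O)C(C[Zn]Br)=C1 | intermediate
22 | (4R,5R)-4-{(1R,2R)-2-(tert-butyldimethylsilyloxy)-1-hydroxy-2-[(2R)-2-methyl-3-oxo-5-(prop-1-en-2-yl)-2,3-dihydrofuran-2-yl]ethyl}-3-methylidene-5-vinyldihydrofuran-2(3H)-one (C8 R) | C=C(C)C1=CC(=O)[C@](C)(O1)[C@H](O[Si](C)(C)C(C)(C)C)[C@H](O)[C@@H]1[C@@H](C=C)OC(=O)C1=C | intermediate
23 | isobutyric acid (2-methylpropanoic acid) | CC(C)C(=O)O | starting material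
24 | (1S,2R)-2-(tert-butyldimethylsilyloxy)-2-[(2R)-2-methyl-3-oxo-5-(prop-1-en-2-yl)-2,3-dihydrofuran-2-yl]-1-[(2R,3S)-4-methylidene-5-oxo-2-vinyltetrahydrofuran-3-yl]ethyl 2-methylpropanoate (C8 S) | C=C(C)C1=CC(=O)[C@](C)(O1)[C@H](O[Si](C)(C)C(C)(C)C)[C@@H](OC(=O)C(C)C)[C@@H]1[C@@H](C=C)OC(=O)C1=C | intermediate
25 | (4Z,6R,7S,8S,9R,10R)-9-(tert-butyldimethylsilyloxy)-8-(2-methylpropanoyloxy)-1-oxo-3,10-epoxygermacra-2,4,11(13)-trien-12,6-olide | C=C1C(=O)O[C@@H]2/C=C(/C)C3=CC(=O)[C@](C)(O3)[C@H](O[Si](C)(C)C(C)(C)C)[C@@H](OC(=O)C(C)C)[C@@H]12 | intermediate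
26 | CNP0265772.1, (4Z,6R,7S,8S,9R,10R)-9-hydroxy-8-(2-methylpropanoyloxy)-1-oxo-3,10-epoxygermacra-2,4,11(13)-trien-12,6-olide | C=C1C(=O)O[C@@H]2/C=C(/C)C3=CC(=O)[C@](C)(O3)[C@H](O)[C@@H](OC(=O)C(C)C)[C@@H]12 | target

**Totals**
Total step count: 16. Longest linear sequence: 10 steps (1 → 26 through steps 1–6 and 13–16; equally 11 → 26 through steps 7–16).

**The three steps most likely to fail**

Step 15 (ring-closing metathesis). A trisubstituted, furanone-conjugated alkene has to form in a medium ring, and dimerisation through the vinyl group or a stalled carbene on the isopropenyl side are the likely failures. The fallback is a relay ring-closing metathesis; it sets out from lactone 3 and comes back to the route at macrocycle 25. Commercial (E)-3-methylpent-2-en-4-yn-1-ol is O-allylated (NaH, allyl bromide, THF, 0 °C) to the relay enyne (E)-5-(allyloxy)-3-methylpent-3-en-1-yne F1. n-BuLi (THF, −78 °C) turns it into the relay lithium acetylide F2, which adds to 3 to give the relay O-trimethylsilyl hemiketal F3 and, after the dilute-acid work-up, the relay hemiketal F4. (Ph3P)AuNTf2 then gives the relay furanone F5, CSA/MeOH the relay diol F6 and NaIO4 the relay aldehyde F7. Zinc-mediated allylation with 20 (through 21) gives the relay alcohol F8, and Mitsunobu esterification with 23 gives the relay isobutyrate F9. With the second-generation Hoveyda–Grubbs catalyst the ruthenium carbene loads on the terminal allyl ether, closes onto the trisubstituted alkene with loss of 2,5-dihydrofuran and is thereby placed on C4, from where it ring-closes onto the C6 vinyl group to give 25.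

Step 14 (Mitsunobu inversion). C8 is flanked by two branched carbons, and elimination toward the allylic C7–H or simple non-reaction are the likely failures. The fallback is oxidation, Felkin–Anh reduction and acylation with retention; it sets out from 22 and comes back at 24. Dess–Martin periodinane (CH2Cl2, 0 °C, no base) gives the C8 ketone F10. NaBH4 with CeCl3·7H2O (MeOH, −78 °C) should deliver hydride anti to the α-silyloxy group without 1,4-reduction of the methylene lactone and give the 8S alcohol F11. Isobutyryl chloride, pyridine and DMAP (CH2Cl2, 0 °C) then give 24. The ketone must be kept free of base because C7–H is both α to it and allylic.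

Step 13 (Barbier allylation). Two stereocentres are set at once, aldehyde 10 can lose the furanone oxygen by β-elimination if the medium turns basic, and the C8 configuration of 22 rests on a chair transition state and should be confirmed before step 14. The fallback replaces the organozinc by an isolated allylboron reagent; it sets out from 20 and comes back at 22. B2pin2 with Pd2(dba)3 (2.5 mol %, toluene/DMSO, rt) converts 20 into the pinacol allylboronate F12. Heating F12 with 10 in toluene (60–80 °C, neutral, anhydrous) gives, through the same ring-locked chair, the pinacol borate ester F13, which aqueous NaHCO3 hydrolyses to 22.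

**Further compounds**
F1 | step 15 | relay enyne, (E)-5-(allyloxy)-3-methylpent-3-en-1-yne | C#C/C(C)=C/COCC=C
F2 | step 15 | relay lithium acetylide, lithium (E)-5-(allyloxy)-3-methylpent-3-en-1-yn-1-ide | [Li]C#C/C(C)=C/COCC=C
F3 | step 15 | relay O-trimethylsilyl hemiketal (2-O-TMS ether of F4; both anomers) | C=CCOC/C=C(\C)C#CC1(O)[C@](C)(O[Si](C)(C)C)[C@H](O[Si](C)(C)C(C)(C)C)[C@@H](CO[Si](C)(C)C(C)(C)C)O1
F4 | step 15 | relay hemiketal, 1-C-[(E)-5-(allyloxy)-3-methylpent-3-en-1-yn-1-yl]-3,5-bis-O-(tert-butyldimethylsilyl)-2-C-methyl-D-ribofuranose | C=CCOC/C=C(\C)C#CC1(O)[C@](C)(O)[C@H](O[Si](C)(C)C(C)(C)C)[C@@H](CO[Si](C)(C)C(C)(C)C)O1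
F5 | step 15 | relay furanone, (2R)-5-[(E)-4-(allyloxy)but-2-en-2-yl]-2-[(1R,2R)-1,3-bis(tert-butyldimethylsilyloxy)-2-hydroxypropyl]-2-methylfuran-3(2H)-one | C=CCOC/C=C(\C)C1=CC(=O)[C@](C)(O1)[C@H](O[Si](C)(C)C(C)(C)C)[C@H](O)CO[Si](C)(C)C(C)(C)C
F6 | step 15 | relay diol, (2R)-5-[(E)-4-(allyloxy)but-2-en-2-yl]-2-[(1R,2R)-1-(tert-butyldimethylsilyloxy)-2,3-dihydroxypropyl]-2-methylfuran-3(2H)-one | C=CCOC/C=C(\C)C1=CC(=O)[C@](C)(O1)[C@H](O[Si](C)(C)C(C)(C)C)[C@H](O)CO
F7 | step 15 | relay aldehyde, (2S)-2-{(2R)-5-[(E)-4-(allyloxy)but-2-en-2-yl]-2-methyl-3-oxo-2,3-dihydrofuran-2-yl}-2-(tert-butyldimethylsilyloxy)acetaldehyde | C=CCOC/C=C(\C)C1=CC(=O)[C@](C)(O1)[C@H](O[Si](C)(C)C(C)(C)C)C=O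
F8 | step 15 | relay alcohol, analogue of 22 (C8 R) with the (E)-4-(allyloxy)but-2-en-2-yl group on the furanone | C=CCOC/C=C(\C)C1=CC(=O)[C@](C)(O1)[C@H](O[Si](C)(C)C(C)(C)C)[C@H](O)[C@@H]1[C@@H](C=C)OC(=O)C1=C
F9 | step 15 | relay isobutyrate, analogue of 24 (C8 S) with the (E)-4-(allyloxy)but-2-en-2-yl group on the furanone | C=CCOC/C=C(\C)C1=CC(=O)[C@](C)(O1)[C@H](O[Si](C)(C)C(C)(C)C)[C@@H](OC(=O)C(C)C)[C@@H]1[C@@H](C=C)OC(=O)C1=C
F10 | step 14 | C8 ketone, (4S,5R)-4-{(2S)-2-(tert-butyldimethylsilyloxy)-2-[(2R)-2-methyl-3-oxo-5-(prop-1-en-2-yl)-2,3-dihydrofuran-2-yl]acetyl}-3-methylidene-5-vinyldihydrofuran-2(3H)-one | C=C(C)C1=CC(=O)[C@](C)(O1)[C@H](O[Si](C)(C)C(C)(C)C)C(=O)[C@@H]1[C@@H](C=C)OC(=O)C1=C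
F11 | step 14 | 8S alcohol, (4R,5R)-4-{(1S,2R)-2-(tert-butyldimethylsilyloxy)-1-hydroxy-2-[(2R)-2-methyl-3-oxo-5-(prop-1-en-2-yl)-2,3-dihydrofuran-2-yl]ethyl}-3-methylidene-5-vinyldihydrofuran-2(3H)-one | C=C(C)C1=CC(=O)[C@](C)(O1)[C@H](O[Si](C)(C)C(C)(C)C)[C@@H](O)[C@@H]1[C@@H](C=C)OC(=O)C1=C
F12 | step 13 | pinacol allylboronate, (5R)-3-[(4,4,5,5-tetramethyl-1,3,2-dioxaborolan-2-yl)methyl]-5-vinylfuran-2(5H)-one | C=C[C@H]1OC(=O)C(CB2OC(C)(C)C(C)(C)O2)=C1
F13 | step 13 | pinacol borate ester of 22 (O8–B bond; in flask) | C=C(C)C1=CC(=O)[C@](C)(O1)[C@H](O[Si](C)(C)C(C)(C)C)[C@H](OB2OC(C)(C)C(C)(C)O2)[C@@H]1[C@@H](C=C)OC(=O)C1=C
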